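The flavone is cut through ring C at C4–C4a and O1–C2. This leaves phloroglucinol as ring A and an aroyl(methoxy)acetate that already carries C2, C3–OMe, C4 and the prenylated ring B. A neutral Mentzer melt forges both bonds at once and thereby builds the pyranone. It exploits ring A: the oxygens on C5, C7 and C8a and the carbons C4a, C6 and C8 map onto threefold-symmetric phloroglucinol, so every acylation and closure site leads to the same 5,7-dihydroxychromone and ring A stays unprotected. The precursor is ethyl 2-methoxy-3-oxo-3-arylpropanoate with its catechol capped as a bis-TIPS ether, sturdier than TBS in a hot phenolic melt yet fluoride-labile.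

Key step: step 6

Assumption: the target has no stereocentre, and its only acyclic C=C carries two identical methyl groups, so it is achiral and there is no enantiomer to select. The stereocentres of 8, 9, 12 and 13 are transient and are erased by the end of step 6.

Step 1
Reactants: 1 5-bromovanillin
Product: 2 3-bromo-4,5-dihydroxybenzaldehyde
Conditions: AlCl3, pyridine, CH2Cl2, reflux; then aq HCl
Reagents that add atoms: none
Why: Lewis-acid aryl methyl ether cleavage, in which AlCl3 chelates the ortho hydroxy/methoxy pair and pyridine removes the activated methyl group by SN2; this is a standard selective demethylation of guaiacol-type aldehydes that leaves the aldehyde and the aryl bromide untouched.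

Step 2
Reactants: 2 3-bromo-4,5-dihydroxybenzaldehyde
Product: 3 3-bromo-4,5-bis(triisopropylsilyloxy)benzaldehyde
Conditions: TIPSOTf (2.4 equiv), 2,6-lutidine, CH2Cl2, 0 °C to rt
Reagents that add atoms: triisopropylsilyl trifluoromethanesulfonate (TIPSOTf), CC(C)[Si](OS(=O)(=O)C(F)(F)F)(C(C)C)C(C)C
Why: O-silylation with a silyl triflate and a hindered pyridine base, reactive enough for the oxygen wedged between bromine and the neighbouring silyloxy group, installs aryl TIPS ethers that resist protic and nucleophilic cleavage far better than TBS ethers and still fall to fluoride.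

Step 3
Reactants: 3 3-bromo-4,5-bis(triisopropylsilyloxy)benzaldehyde; 4 tributyl(3-methylbut-2-en-1-yl)stannane (prenyltributyltin)
Product: 5 3-(3-methylbut-2-enyl)-4,5-bis(triisopropylsilyloxy)benzaldehyde
Conditions: Pd(PPh3)4 (5 mol %), degassed DMF, 90 °C, Ar; tin residues removed on K2CO3–silica
Reagents that add atoms: none
Why: Stille cross-coupling runs without base or fluoride, so the aldehyde and silyl ethers should survive, and reductive elimination from the less hindered primary η1-prenyl palladium species should deliver the linear 3-methylbut-2-enyl arene.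

Step 4
Reactants: 5 3-(3-methylbut-2-enyl)-4,5-bis(triisopropylsilyloxy)benzaldehyde; 6 ethyl methoxyacetate
Product: 8 ethyl 3-hydroxy-2-methoxy-3-[3-(3-methylbut-2-enyl)-4,5-bis(triisopropylsilyloxy)phenyl]propanoate (racemic syn/anti mixture), via lithium enolate 7 (not isolated)
Conditions: LDA (commercial solution), 6, THF, −78 °C; then 5, −78 °C; AcOH quench at −78 °C
Reagents that add atoms: none
Why: Lithium-enolate aldol addition of an alkoxyacetate to a non-enolisable aromatic aldehyde; the two new stereocentres form without control, which is harmless because one is oxidised in step 5 and the other becomes sp2 in step 6.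

Step 5
Reactants: 8 ethyl 3-hydroxy-2-methoxy-3-[3-(3-methylbut-2-enyl)-4,5-bis(triisopropylsilyloxy)phenyl]propanoate
Product: 9 ethyl 2-methoxy-3-oxo-3-[3-(3-methylbut-2-enyl)-4,5-bis(triisopropylsilyloxy)phenyl]propanoate (racemic and enolisable)
Conditions: Dess–Martin periodinane (1.2 equiv), CH2Cl2, 0 °C to rt
Reagents that add atoms: none
Why: Dess–Martin oxidation turns the benzylic secondary alcohol into the aryl ketone under near-neutral conditions that spare the trisubstituted alkene, silyl ethers and ester, and a small excess with a short reaction time limits attack at C2–H.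

Step 6
Reactants: 9 ethyl 2-methoxy-3-oxo-3-[3-(3-methylbut-2-enyl)-4,5-bis(triisopropylsilyloxy)phenyl]propanoate; 10 phloroglucinol (anhydrous)
Product: 14 3',4'-bis-O-TIPS-uralenol 3-methyl ether, via aroyl(methoxy)ketene 11 (not isolated), via C-acylphloroglucinol triketone 12 (not isolated), via cyclic hemiketal 13 (not isolated)
Conditions: 10 (2.5 equiv, dried), melt with minimum Ph2O, 230–240 °C (microwave or metal bath), Ar sweep to carry off EtOH and H2O, 15–30 min
Reagents that add atoms: none
Why: Mentzer pyrone synthesis: the enol of 9 loses ethanol through a six-centre transition state to give ketene 11, whose central carbon is taken up by phloroglucinol at a ring CH (through its keto tautomer, or at oxygen first with the aryl ester reverting to 11 until carbon wins), which sets C4–C4a and gives triketone 12. A phenol oxygen flanking the new acyl group then adds to the B-ring ketone carbon in a 6-exo-trig closure to hemiketal 13, and loss of water sets O1–C2 within an aromatic 4-pyranone, an irreversible exit that drains the reversible O-acylation equilibria. The closest known reaction type is the solvent-free thermal or microwave condensation of phloroglucinol with ethyl aroylacetates, 2-substituted ones included, to 5,7-dihydroxyflavones. No stereocentre is created, since the racemic C2 of 9 and the transient centres of 12 and 13 end as sp2 C3 and C2. The step needs chromone rather than 4-arylcoumarin formation, secured by the absence of any acid that would activate the ketone for Pechmann-type ring attack while the ketene carbon is the strongest electrophile present, and it needs no regiocontrol because all three CH and all three OH sites of 10 are equivalent, with excess 10 and the deactivating new carbonyl holding back a second annulation. The TIPS ethers keep O4' blocked so that no free phenol can attack the neighbouring prenyl alkene in the melt, and any silyl shuffling onto ring A would be erased in step 7.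

Step 7
Reactants: 14 3',4'-bis-O-TIPS-uralenol 3-methyl ether
Product: 15 uralenol 3-methyl ether
Conditions: TBAF (2.5 equiv), AcOH (2.5 equiv), THF, 0 °C to rt, Ar
Reagents that add atoms: none
Why: Fluoride-mediated desilylation driven by Si–F bond formation; the acetic acid buffer keeps the catechol and 7-OH protonated so that no catecholate is exposed to oxidation, and no acid strong enough to close O4' onto the prenyl alkene is present.

Compound list
1 | 5-bromovanillin | COc1cc(C=O)cc(Br)c1O | starting material
2 | 3-bromo-4,5-dihydroxybenzaldehyde | O=Cc1cc(O)c(O)c(Br)c1 | intermediate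
3 | 3-bromo-4,5-bis(triisopropylsilyloxy)benzaldehyde | O=Cc1cc(Br)c(O[Si](C(C)C)(C(C)C)C(C)C)c(O[Si](C(C)C)(C(C)C)C(C)C)c1 | intermediate
4 | tributyl(3-methylbut-2-en-1-yl)stannane | CCCC[Sn](CCCC)(CCCC)CC=C(C)C | starting material
5 | 3-(3-methylbut-2-enyl)-4,5-bis(triisopropylsilyloxy)benzaldehyde | O=Cc1cc(CC=C(C)C)c(O[Si](C(C)C)(C(C)C)C(C)C)c(O[Si](C(C)C)(C(C)C)C(C)C)c1 | intermediate
6 | ethyl methoxyacetate | CCOC(=O)COC | starting material
7 | lithium enolate of ethyl methoxyacetate (not isolated) | CCOC([O-])=COC.[Li+] | intermediate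
8 | ethyl 3-hydroxy-2-methoxy-3-[3-(3-methylbut-2-enyl)-4,5-bis(triisopropylsilyloxy)phenyl]propanoate, racemic syn/anti mixture | CCOC(=O)C(OC)C(O)c1cc(CC=C(C)C)c(O[Si](C(C)C)(C(C)C)C(C)C)c(O[Si](C(C)C)(C(C)C)C(C)C)c1 | intermediate
9 | ethyl 2-methoxy-3-oxo-3-[3-(3-methylbut-2-enyl)-4,5-bis(triisopropylsilyloxy)phenyl]propanoate, racemic | CCOC(=O)C(OC)C(=O)c1cc(CC=C(C)C)c(O[Si](C(C)C)(C(C)C)C(C)C)c(O[Si](C(C)C)(C(C)C)C(C)C)c1 | intermediate
10 | phloroglucinol | Oc1cc(O)cc(O)c1 | starting material
11 | aroyl(methoxy)ketene (not isolated) | COC(=C=O)C(=O)c1cc(CC=C(C)C)c(O[Si](C(C)C)(C(C)C)C(C)C)c(O[Si](C(C)C)(C(C)C)C(C)C)c1 | intermediate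
12 | 2-methoxy-1-(2,4,6-trihydroxyphenyl)-3-[3-(3-methylbut-2-enyl)-4,5-bis(triisopropylsilyloxy)phenyl]propane-1,3-dione, racemic (not isolated) | COC(C(=O)c1c(O)cc(O)cc1O)C(=O)c1cc(CC=C(C)C)c(O[Si](C(C)C)(C(C)C)C(C)C)c(O[Si](C(C)C)(C(C)C)C(C)C)c1 | intermediate
13 | 2,5,7-trihydroxy-3-methoxy-2-arylchroman-4-one hemiketal, stereoisomer mixture (not isolated) | COC1C(=O)c2c(O)cc(O)cc2OC1(O)c1cc(CC=C(C)C)c(O[Si](C(C)C)(C(C)C)C(C)C)c(O[Si](C(C)C)(C(C)C)C(C)C)c1 | intermediate
14 | 5,7-dihydroxy-3-methoxy-2-[3-(3-methylbut-2-enyl)-4,5-bis(triisopropylsilyloxy)phenyl]-4H-chromen-4-one (3',4'-bis-O-TIPS-uralenol 3-methyl ether) | COc1c(-c2cc(CC=C(C)C)c(O[Si](C(C)C)(C(C)C)C(C)C)c(O[Si](C(C)C)(C(C)C)C(C)C)c2)oc2cc(O)cc(O)c2c1=O | intermediate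
15 | uralenol 3-methyl ether (achiral) | COc1c(-c2cc(O)c(O)c(CC=C(C)C)c2)oc2cc(O)cc(O)c2c1=O | target

Total step count: 7. Longest linear sequence: 7 steps (1 to 15); compounds 4, 6 and 10 enter as purchased materials.

Steps most likely to fail

Step 6 (key step). The ketene may be consumed by dimerisation or by traces of water (hydrolysis, then decarboxylation). Silyl groups may migrate to the ring-A phenols at 230–240 °C, after which the freed O4' could cyclise onto the prenyl alkene. The lipophilic ester may also mix poorly with the molten phenol. The fallback sets out from 10 and 5 and comes back at 14. It assembles the same 1,3-dicarbonyl array at low temperature and closes ring C as in the last stage of a Baker–Venkataraman flavone synthesis. Hoesch acylation of 10 with methoxyacetonitrile (ZnCl2, HCl, Et2O, then hot water) gives 2-methoxy-1-(2,4,6-trihydroxyphenyl)ethanone F1. MOMCl and NaH in DMF convert this into 2-methoxy-1-[2,4,6-tris(methoxymethoxy)phenyl]ethanone F2. Deprotonation with LDA at −78 °C and addition to aldehyde 5 gives the β-hydroxy ketone F3, and Dess–Martin oxidation gives the 2-methoxy-1,3-diketone F4. Dilute HCl in MeOH at 40–50 °C removes the three MOM groups, whereupon 12 and 13 form and dehydrate to 14. The aryl TIPS ethers are expected to outlast this mild acid and keep O4' masked.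

Step 3. Oxidative addition next to the bulky silyloxy group may be sluggish, the allyl unit may transfer from tin to the aldehyde carbonyl, or coupling may occur through the tertiary allyl terminus. The fallback runs from 3 back to 5 and inverts the polarity, so that the arene is the nucleophile and prenyl bromide the electrophile. The aldehyde is masked with HC(OMe)3 and catalytic PPTS in MeOH as the bromoaryl dimethyl acetal F5. Bromine–lithium exchange follows (n-BuLi, THF, −78 °C, where the bulky TIPS group resists an O-to-C silyl shift). Transmetalation with CuBr·SMe2 and alkylation with prenyl bromide at its primary carbon then give the prenylated dimethyl acetal F6. PPTS in wet acetone releases 5.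

Step 5. Further oxidation at the doubly activated C2–H may occur, or 8 may undergo retro-aldol cleavage before oxidation is complete. The fallback runs from 5 back to 9 and bypasses steps 4 and 5. It sets the ketone oxidation level before C–C bond formation and makes the bond by a crossed Claisen acylation. Pinnick oxidation of 5 (NaClO2, NaH2PO4, large excess of 2-methyl-2-butene, t-BuOH/H2O) gives the benzoic acid F7, and CDI in THF gives the acyl imidazolide F8. Addition of F8 to two equivalents of lithium enolate 7 at −78 °C gives 9 after a mildly acidic quench.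

Further compounds
F1 | step 6 | 2-methoxy-1-(2,4,6-trihydroxyphenyl)ethanone | COCC(=O)c1c(O)cc(O)cc1O
F2 | step 6 | 2-methoxy-1-[2,4,6-tris(methoxymethoxy)phenyl]ethanone | COCC(=O)c1c(OCOC)cc(OCOC)cc1OCOC
F3 | step 6 | 3-hydroxy-2-methoxy-3-[3-(3-methylbut-2-enyl)-4,5-bis(triisopropylsilyloxy)phenyl]-1-[2,4,6-tris(methoxymethoxy)phenyl]propan-1-one, racemic diastereomer mixture | COC(C(=O)c1c(OCOC)cc(OCOC)cc1OCOC)C(O)c1cc(CC=C(C)C)c(O[Si](C(C)C)(C(C)C)C(C)C)c(O[Si](C(C)C)(C(C)C)C(C)C)c1
F4 | step 6 | 2-methoxy-3-[3-(3-methylbut-2-enyl)-4,5-bis(triisopropylsilyloxy)phenyl]-1-[2,4,6-tris(methoxymethoxy)phenyl]propane-1,3-dione, racemic | COC(C(=O)c1c(OCOC)cc(OCOC)cc1OCOC)C(=O)c1cc(CC=C(C)C)c(O[Si](C(C)C)(C(C)C)C(C)C)c(O[Si](C(C)C)(C(C)C)C(C)C)c1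
F5 | step 3 | 1-bromo-5-(dimethoxymethyl)-2,3-bis(triisopropylsilyloxy)benzene | COC(OC)c1cc(Br)c(O[Si](C(C)C)(C(C)C)C(C)C)c(O[Si](C(C)C)(C(C)C)C(C)C)c1
F6 | step 3 | 5-(dimethoxymethyl)-1-(3-methylbut-2-enyl)-2,3-bis(triisopropylsilyloxy)benzene | COC(OC)c1cc(CC=C(C)C)c(O[Si](C(C)C)(C(C)C)C(C)C)c(O[Si](C(C)C)(C(C)C)C(C)C)c1
F7 | step 5 | 3-(3-methylbut-2-enyl)-4,5-bis(triisopropylsilyloxy)benzoic acid | OC(=O)c1cc(CC=C(C)C)c(O[Si](C(C)C)(C(C)C)C(C)C)c(O[Si](C(C)C)(C(C)C)C(C)C)c1
F8 | step 5 | 1-[3-(3-methylbut-2-enyl)-4,5-bis(triisopropylsilyloxy)benzoyl]imidazole | O=C(n1ccnc1)c1cc(CC=C(C)C)c(O[Si](C(C)C)(C(C)C)C(C)C)c(O[Si](C(C)C)(C(C)C)C(C)C)c1
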